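**Strategy.** In the heptanone chain (C1 benzylic to the 3,4-dihydroxy-5-methoxyphenyl ring, C3 ketone, C5 carbinol), the C5 oxygen and C1 stand in a 1,5-relationship across the C3 carbonyl. C1–C5 plus that oxygen can therefore be folded into a cis-2,6-disubstituted tetrahydropyran-4-one whose C1–O bond is benzylic and removable. One catalytic asymmetric oxa-Diels–Alder reaction forms C1–C2 and O–C5, closes this ring and sets both ring stereocentres; hydrogenolysis later erases the C1 centre and frees the (5R)-alcohol. The precursors are an (E)-2-silyloxy diene carrying the guaiacylethyl arm and 5-hydroxyvanillin whose catechol oxygens are masked as benzyl carbonates, which make the aldehyde electron-poor yet remain hydrogenolysable.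

Key step: step 6

Assumption: the (1R,2S)-aminoindanol-derived chromium catalyst is taken to expose the Re face of the aryl aldehyde (giving 2R), by analogy with its behaviour towards other aldehydes; if a trial run shows the opposite sense, the mirror-image catalyst is used with no other change.

**Step 1**
Reactants: 1 5-hydroxyvanillin (3,4-dihydroxy-5-methoxybenzaldehyde)
Product: 2 3,4-bis[(benzyloxycarbonyl)oxy]-5-methoxybenzaldehyde
Conditions: CbzCl (2.5 equiv), Et3N (2.6 equiv, added slowly), CH2Cl2, −10 → 0 °C
Reagents that add atoms: benzyl chloroformate, O=C(Cl)OCc1ccccc1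
Why: O-alkoxycarbonylation of both phenols by the chloroformate; with the chloroformate in excess and the amine added last, the second acylation should outrun closure to the cyclic catechol carbonate.

**Step 2**
Reactants: 3 dihydroconiferyl alcohol [4-(3-hydroxypropyl)-2-methoxyphenol]
Product: 4 3-[4-(benzyloxy)-3-methoxyphenyl]propan-1-ol
Conditions: BnBr (1.1 equiv), K2CO3, acetone, reflux
Reagents that add atoms: benzyl bromide, BrCc1ccccc1
Why: Williamson ether synthesis in which the carbonate base deprotonates only the phenol, so the primary alcohol should remain free.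

**Step 3**
Reactants: 4 3-[4-(benzyloxy)-3-methoxyphenyl]propan-1-ol
Product: 5 3-[4-(benzyloxy)-3-methoxyphenyl]propanal
Conditions: Dess–Martin periodinane (1.2 equiv), CH2Cl2, 0 °C → rt
Reagents that add atoms: none
Why: Dess–Martin oxidation of a primary alcohol stops at the aldehyde and tolerates the benzyl ether and the electron-rich arene.

**Step 4**
Reactants: 5 3-[4-(benzyloxy)-3-methoxyphenyl]propanal; 6 1-(triphenylphosphoranylidene)propan-2-one
Product: 7 (E)-6-[4-(benzyloxy)-3-methoxyphenyl]hex-3-en-2-one
Conditions: toluene, 80 °C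
Reagents that add atoms: none
Why: Wittig olefination with a ketone-stabilised ylide, which should give the E-enone selectively.

**Step 5**
Reactants: 7 (E)-6-[4-(benzyloxy)-3-methoxyphenyl]hex-3-en-2-one
Product: 8 (E)-6-[4-(benzyloxy)-3-methoxyphenyl]-2-(triethylsilyloxy)hexa-1,3-diene
Conditions: TESOTf (1.2 equiv), Et3N (2 equiv), Et2O, 0 °C; filtration through Et3N-deactivated silica
Reagents that add atoms: triethylsilyl trifluoromethanesulfonate, CC[Si](CC)(CC)OS(=O)(=O)C(F)(F)F
Why: Soft enolisation (silyl triflate/amine) should remove a proton from the methyl group under kinetic control, giving the cross-conjugated 2-silyloxy diene and leaving the E-alkene untouched.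

**Step 6**
Reactants: 2 3,4-bis[(benzyloxycarbonyl)oxy]-5-methoxybenzaldehyde; 8 (E)-6-[4-(benzyloxy)-3-methoxyphenyl]-2-(triethylsilyloxy)hexa-1,3-diene
Product: 10 (2R,6R)-2-[3,4-bis(benzyloxycarbonyloxy)-5-methoxyphenyl]-6-{2-[4-(benzyloxy)-3-methoxyphenyl]ethyl}tetrahydro-4H-pyran-4-one, via enol silane cycloadduct 9 (not isolated)
Conditions: (1R,2S)-tridentate Schiff-base Cr(III)Cl catalyst [from 3-(1-adamantyl)-2-hydroxy-5-methylbenzaldehyde and cis-1-amino-2-indanol] (10 mol %), 4 Å MS, TBME (ca. 2 M), rt; then TFA (cat.), wet CH2Cl2, 0 °C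
Reagents that add atoms: none
Why: The chromium(III) Lewis acid binds the aldehyde oxygen, and the enol-ether CH2 terminus of the diene bonds to the aldehyde carbon while the carbonyl oxygen bonds to the alkyl-bearing diene terminus, in a concerted but asynchronous oxa-[4+2] cycloaddition; this is the established Cr(III)–Schiff-base hetero-Diels–Alder reaction of aldehydes with 4-substituted 2-silyloxy dienes. The six-membered oxacycle is closed by this intermolecular [4π+2π] cycloaddition, both ring bonds (C–C and C–O) forming in one event, and catalytic acid then hydrolyses enol silane 9 to ketone 10 without touching C2 or C6. Ring carbon C2 (chain C1, 2R) is set by the catalyst, which shields one face of the bound aldehyde so that the diene adds to the Re face. Ring carbon C6 (chain C5, 6R) follows from the endo transition state with the E-diene, which places the aryl and arylethyl groups cis. The step needs regioselectivity (secured by the 2-silyloxy group polarising the diene), endo selectivity (secured by the E geometry from the Wittig step and the concerted pathway) and enantiofacial selectivity (secured by the catalyst). The two carbonate groups turn the donor-substituted benzaldehyde into an electron-poor heterodienophile and disfavour ionisation of the new benzylic C–O bond during the acidic desilylation.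

**Step 7**
Reactants: 10 (2R,6R)-2-[3,4-bis(benzyloxycarbonyloxy)-5-methoxyphenyl]-6-{2-[4-(benzyloxy)-3-methoxyphenyl]ethyl}tetrahydro-4H-pyran-4-one
Product: 12 (5R)-1-(3,4-dihydroxy-5-methoxyphenyl)-5-hydroxy-7-(4-hydroxy-3-methoxyphenyl)heptan-3-one, via triphenol pyranone 11 (not isolated)
Conditions: H2 (1–3 bar), 20 % Pd(OH)2/C, EtOAc–EtOH, rt, neutral medium, degassed work-up
Reagents that add atoms: none
Why: Heterogeneous hydrogenolysis should first cleave the two benzyl carbonates (to phenol, CO2 and toluene) and the benzyl ether, and then the ring C2–O bond, benzylic to the now electron-rich ring, to leave a CH2 group; the C6–O bond is never broken, so the carbinol keeps its R configuration, and the neutral medium avoids β-elimination of the β-hydroxy ketone.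

**Compound list**
1 | 5-hydroxyvanillin (3,4-dihydroxy-5-methoxybenzaldehyde) | COc1cc(C=O)cc(O)c1O | starting material
2 | 3,4-bis[(benzyloxycarbonyl)oxy]-5-methoxybenzaldehyde | COc1cc(C=O)cc(OC(=O)OCc2ccccc2)c1OC(=O)OCc1ccccc1 | intermediate
3 | dihydroconiferyl alcohol [4-(3-hydroxypropyl)-2-methoxyphenol] | COc1cc(CCCO)ccc1O | starting material
4 | 3-[4-(benzyloxy)-3-methoxyphenyl]propan-1-ol | COc1cc(CCCO)ccc1OCc1ccccc1 | intermediate
5 | 3-[4-(benzyloxy)-3-methoxyphenyl]propanal | COc1cc(CCC=O)ccc1OCc1ccccc1 | intermediate
6 | 1-(triphenylphosphoranylidene)propan-2-one | CC(=O)C=P(c1ccccc1)(c1ccccc1)c1ccccc1 | starting material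
7 | (E)-6-[4-(benzyloxy)-3-methoxyphenyl]hex-3-en-2-one | CC(=O)/C=C/CCc1ccc(OCc2ccccc2)c(OC)c1 | intermediate
8 | (E)-6-[4-(benzyloxy)-3-methoxyphenyl]-2-(triethylsilyloxy)hexa-1,3-diene | C=C(O[Si](CC)(CC)CC)/C=C/CCc1ccc(OCc2ccccc2)c(OC)c1 | intermediate
9 | (2R,6R)-2-[3,4-bis(benzyloxycarbonyloxy)-5-methoxyphenyl]-6-{2-[4-(benzyloxy)-3-methoxyphenyl]ethyl}-4-(triethylsilyloxy)-3,6-dihydro-2H-pyran (cis) | COc1cc(CC[C@@H]2C=C(O[Si](CC)(CC)CC)C[C@H](c3cc(OC(=O)OCc4ccccc4)c(OC(=O)OCc4ccccc4)c(OC)c3)O2)ccc1OCc1ccccc1 | intermediate
10 | (2R,6R)-2-[3,4-bis(benzyloxycarbonyloxy)-5-methoxyphenyl]-6-{2-[4-(benzyloxy)-3-methoxyphenyl]ethyl}tetrahydro-4H-pyran-4-one (cis) | COc1cc(CC[C@@H]2CC(=O)C[C@H](c3cc(OC(=O)OCc4ccccc4)c(OC(=O)OCc4ccccc4)c(OC)c3)O2)ccc1OCc1ccccc1 | intermediate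
11 | (2R,6R)-2-(3,4-dihydroxy-5-methoxyphenyl)-6-[2-(4-hydroxy-3-methoxyphenyl)ethyl]tetrahydro-4H-pyran-4-one (cis) | COc1cc(CC[C@@H]2CC(=O)C[C@H](c3cc(O)c(O)c(OC)c3)O2)ccc1O | intermediate
12 | (5R)-1-(3,4-dihydroxy-5-methoxyphenyl)-5-hydroxy-7-(4-hydroxy-3-methoxyphenyl)heptan-3-one | COc1cc(CC[C@@H](O)CC(=O)CCc2cc(O)c(O)c(OC)c2)ccc1O | target

**Totals.** Total step count: 7. Longest linear sequence: 6 steps (3 → 4 → 5 → 7 → 8 → 10 → 12).

**Steps most likely to fail**

Step 6. The cycloaddition of an aromatic aldehyde may be slow enough that hydrolysis or oligomerisation of the enol silane diene competes. Facial control may also be incomplete, or the reaction may leak into a stepwise Mukaiyama pathway that erodes the cis relationship. The fallback sets out from 7 and 2 and returns at 10. The methyl group of enone 7 is enolised with the Ipc2BCl antipode that delivers the R carbinol (Et3N, Et2O, −78 → 0 °C), and the boron enolate is added to 2 in a Paterson-type boron aldol reaction. This should give (1R,4E)-1-[3,4-bis(benzyloxycarbonyloxy)-5-methoxyphenyl]-7-[4-(benzyloxy)-3-methoxyphenyl]-1-hydroxyhept-4-en-3-one F1. Acid-catalysed 6-endo oxa-Michael addition of the hydroxyl to the enone (Amberlyst-15, CH2Cl2) should then close the ring to the thermodynamically preferred cis isomer 10. The benzylic centre is fixed by the aldol and C6 by equilibration.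

Step 7. Hydrogenolysis of the ring C–O bond may stall after the protecting groups have gone, or the ketone may be over-reduced when the reaction is forced. The fallback sets out from 10 and returns at 12. Hydrogenolysis is run under mild conditions (Pd/C, EtOAc, 1 atm, stopped once the carbonates and the benzyl ether are cleaved) and the triphenol pyranone 11 is isolated. Its benzylic C–O bond, now para to a free hydroxyl, is then cleaved by ionic hydrogenation (Et3SiH, TFA, CH2Cl2, −20 → 0 °C). This proceeds by ionisation to the p-hydroxybenzylic cation and hydride transfer from the silane, conditions under which a dialkyl ketone is reduced far more slowly.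

Step 1. The mono-acylated catechol may close to the cyclic carbonate in competition with the second acylation, or a carbonate group may be lost on purification. The fallback sets out from 1 and returns at 11. Double Williamson benzylation (BnBr, K2CO3, DMF) should give 3,4-bis(benzyloxy)-5-methoxybenzaldehyde F2. This less electrophilic aldehyde is taken through the same chromium-catalysed cycloaddition with 8 (neat, longer time) to the 4-triethylsilyloxy-3,6-dihydro-2H-pyran cycloadduct F3 and, after acid hydrolysis, the tris(benzyl ether) pyranone F4. The hydrogenolysis conditions of step 7 then remove the three benzyl ethers to give 11 in the flask, which continues to 12.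

**Further compounds**
F1 | step 6 | (1R,4E)-1-[3,4-bis(benzyloxycarbonyloxy)-5-methoxyphenyl]-7-[4-(benzyloxy)-3-methoxyphenyl]-1-hydroxyhept-4-en-3-one | COc1cc(CC/C=C/C(=O)C[C@H](c2cc(OC(=O)OCc3ccccc3)c(OC(=O)OCc3ccccc3)c(OC)c2)O)ccc1OCc1ccccc1
F0 | step 7 | none | none
F2 | step 1 | 3,4-bis(benzyloxy)-5-methoxybenzaldehyde | COc1cc(C=O)cc(OCc2ccccc2)c1OCc1ccccc1
F3 | step 1 | (2R,6R)-2-[3,4-bis(benzyloxy)-5-methoxyphenyl]-6-{2-[4-(benzyloxy)-3-methoxyphenyl]ethyl}-4-(triethylsilyloxy)-3,6-dihydro-2H-pyran | COc1cc(CC[C@@H]2C=C(O[Si](CC)(CC)CC)C[C@H](c3cc(OCc4ccccc4)c(OCc4ccccc4)c(OC)c3)O2)ccc1OCc1ccccc1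
F4 | step 1 | (2R,6R)-2-[3,4-bis(benzyloxy)-5-methoxyphenyl]-6-{2-[4-(benzyloxy)-3-methoxyphenyl]ethyl}tetrahydro-4H-pyran-4-one | COc1cc(CC[C@@H]2CC(=O)C[C@H](c3cc(OCc4ccccc4)c(OCc4ccccc4)c(OC)c3)O2)ccc1OCc1ccccc1
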